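**Retrosynthetic overview**

- The strategy rests on ring D, the dihydropyran fused to ring B at C3'–C4'. Its benzylic C4'' and ring oxygen O1'' are the two termini of an ortho-quinone methide of ring B, and C3''–C2'' is a 2-methylpropene unit with a heteroatom on C3''. Cutting C4''–C3'' and O1''–C2'' gives that quinone methide and 2-methylprop-1-enyl pinacolboronate, with boron marking the (R)-hydroxyl.
- The second oxygen of ring B (later 2'-OH) is carried as an allyl ether. This makes the quinone methide precursor a storable mono-phenol, and the allyl group later supplies C3 and C2 of ring C by Claisen rearrangement to C1' and oxidative cleavage.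
- Ring C is cut at C3–C4 (acylation of the arylacetaldehyde enamine) and at O1–C8a (displacement of fluoride). Ring A is 5-fluororesorcinol, prenylated at the symmetric carbon between its two oxygens, so fluorine alone defines C8a and the prenyl group must end at C6.
- Ring order: ring B (bought), ring D (step 3), ring A elaborated separately (steps 8–11), ring C (step 13), then removal of all four acetals (step 14).

Key step: step 3

Assumption: one enantiomer of the catalyst is taken to favour the (3R)-boronate; a calibration run settles which.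

**Route**

Step 1
Reactants: 1 2,6-dihydroxybenzaldehyde; 2 allyl bromide
Product: 3 2-(allyloxy)-6-hydroxybenzaldehyde
Conditions: K2CO3 (1.0 equiv), 2 (1.0 equiv), DMF, rt
Reagents that add atoms: none
Why: Williamson ether synthesis; after the first alkylation the remaining hydroxyl is hydrogen-bonded to the aldehyde and much less nucleophilic, so the mono-ether should dominate.

Step 2
Reactants: 3 2-(allyloxy)-6-hydroxybenzaldehyde
Product: 4 3-(allyloxy)-2-(hydroxymethyl)phenol
Conditions: NaBH4, THF–MeOH, 0 °C; aq. NH4Cl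
Reagents that add atoms: none
Why: Borohydride reduction of the aldehyde by hydride addition, kept cold and quenched at neutral pH so that the doubly oxygen-flanked benzylic alcohol does not ionise.

Step 3
Reactants: 4 3-(allyloxy)-2-(hydroxymethyl)phenol; 5 2-methylprop-1-enylboronic acid pinacol ester
Product: 7 (3R)-5-(allyloxy)-2,2-dimethyl-3-(4,4,5,5-tetramethyl-1,3,2-dioxaborolan-2-yl)chroman, via ortho-quinone methide 6 (not isolated)
Conditions: 3,3'-bis(2,4,6-triisopropylphenyl)-1,1'-binaphthyl-2,2'-diyl N-(trifluoromethylsulfonyl)phosphoramide (10 mol%, the enantiomer that gives the (3R)-boronate), 5 (4 equiv), 5 Å molecular sieves, CH2Cl2, 0 °C, 4 added over 8 h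
Reagents that add atoms: none
Why: Proposed new method: the acid ionises the benzylic alcohol of 4, which is flanked by a hydroxyl and an ether oxygen, to the hydrogen-bonded ortho-quinone methide 6, whose methylene carbon is attacked by the boron-bearing carbon of 5 because the positive charge then develops on the tertiary carbon (further supported by the adjacent C–B bond), where the quinone methide oxygen captures it. The closest known reaction type is the chiral Brønsted acid (phosphoric acid or N-triflylphosphoramide) catalysed inverse-electron-demand oxa-[4+2] cycloaddition of in situ generated ortho-quinone methides with styrenes and enol ethers; an alkenylboronate as the 2π partner is the untested element, and the N-triflyl amide is chosen over the parent phosphoric acid because this alkene is weakly nucleophilic and has no hydrogen-bond donor. Ring D closes in an asynchronous [4+2] mode, the C4–C3 bond first and the six-membered ring completed by O1–C2 bond formation at the tertiary carbon. The single new stereocentre C3 is fixed by which face of the alkene bonds to the methylene; as neither partner is chiral it is controlled by the catalyst alone, which holds 6 through a hydrogen bond to its carbonyl oxygen inside the pocket of the two triisopropylphenyl groups while its phosphoryl oxygen can engage the weakly Lewis-acidic boron. The step needs regioselectivity, secured by the tertiary cation, and chemoselectivity over self-alkylation of 4 and over alkenyl transfer with loss of boron, secured by slow addition of 4 into excess 5, by the single free phenol of 4 (the product has none) and by the hindered, weakly Lewis-acidic pinacol ester, which should not bind the quinone methide oxygen.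

Step 4
Reactants: 7 (3R)-5-(allyloxy)-2,2-dimethyl-3-(4,4,5,5-tetramethyl-1,3,2-dioxaborolan-2-yl)chroman
Product: 8 (3R)-5-(allyloxy)-2,2-dimethylchroman-3-ol
Conditions: NaBO3·4H2O (3 equiv), THF–H2O 1:1, rt
Reagents that add atoms: sodium perborate tetrahydrate NaBO3·4H2O, [Na+].[O-]OB=O.O.O.O.O
Why: Boronate oxidation, in which perborate adds to boron and C3 migrates from boron to oxygen with retention, so the (3R)-boronate should give the (3R)-alcohol while the mild oxidant leaves the allyl ether untouched.

Step 5
Reactants: 8 (3R)-5-(allyloxy)-2,2-dimethylchroman-3-ol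
Product: 10 (3R)-6-allyl-2,2-dimethylchroman-3,5-diol, via dienone 9 (not isolated)
Conditions: PhNEt2, 190 °C, sealed tube
Reagents that add atoms: none
Why: Aromatic Claisen rearrangement, the [3,3] shift delivering the allyl group to C6, the only unsubstituted ortho position, through dienone 9, which tautomerises to the phenol; C3 is not involved.

Step 6
Reactants: 10 (3R)-6-allyl-2,2-dimethylchroman-3,5-diol
Product: 11 (3R)-6-allyl-3,5-bis(methoxymethoxy)-2,2-dimethylchroman
Conditions: NaH (2.5 equiv), MOMCl (3 equiv), THF–DMF, 0 °C → rt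
Reagents that add atoms: chloromethyl methyl ether, COCCl
Why: Williamson-type alkylation of both the phenoxide and the secondary alkoxide, giving base-stable acetals that survive the enamine acylation and the fluoride displacement.

Step 7
Reactants: 11 (3R)-6-allyl-3,5-bis(methoxymethoxy)-2,2-dimethylchroman
Product: 13 2-[(3R)-3,5-bis(methoxymethoxy)-2,2-dimethylchroman-6-yl]acetaldehyde, via diol 12 (not isolated)
Conditions: OsO4 (2 mol%), NaIO4 (4 equiv), 2,6-lutidine, dioxane–H2O 3:1, rt
Reagents that add atoms: osmium tetroxide, O=[Os](=O)(=O)=O; sodium periodate, [Na+].[O-]I(=O)(=O)=O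
Why: Lemieux–Johnson oxidation, OsO4 dihydroxylating the terminal alkene to diol 12 (both epimers at the new carbinol, of no consequence) and periodate cleaving it to the aldehyde, with 2,6-lutidine suppressing over-oxidation.

Step 8
Reactants: 14 5-fluororesorcinol
Product: 15 1-fluoro-3,5-bis(methoxymethoxy)benzene
Conditions: MOMCl (2.5 equiv), iPr2NEt (3 equiv), CH2Cl2, 0 °C → rt
Reagents that add atoms: chloromethyl methyl ether, COCCl
Why: Alkylation of both phenols gives two strong ortho-directing acetal groups that are removable with acid at the end.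

Step 9
Reactants: 15 1-fluoro-3,5-bis(methoxymethoxy)benzene; 16 1-bromo-3-methylbut-2-ene
Product: 18 5-fluoro-1,3-bis(methoxymethoxy)-2-(3-methylbut-2-enyl)benzene, via aryllithium 17 (not isolated)
Conditions: n-BuLi, THF, −78 → −40 °C; CuI (10 mol%), 16, −40 °C → rt
Reagents that add atoms: none
Why: Directed ortho-metalation, n-BuLi being expected to deprotonate the position chelated by both acetal oxygens, followed by copper-catalysed allylation at the primary carbon of 16 without allylic transposition.

Step 10
Reactants: 18 5-fluoro-1,3-bis(methoxymethoxy)-2-(3-methylbut-2-enyl)benzene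
Product: 20 6-fluoro-2,4-bis(methoxymethoxy)-3-(3-methylbut-2-enyl)benzoic acid, via aryllithium 19 (not isolated)
Conditions: n-BuLi, THF, −78 °C; CO2, −78 °C → rt; 1 M HCl to pH 4, 0 °C
Reagents that add atoms: carbon dioxide, O=C=O
Why: Second directed ortho-metalation at one of the two symmetry-equivalent remaining positions, each flanked by fluorine and an acetal oxygen, then carboxylation; at −78 °C the ortho-fluoroaryllithium should not lose LiF.

Step 11
Reactants: 20 6-fluoro-2,4-bis(methoxymethoxy)-3-(3-methylbut-2-enyl)benzoic acid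
Product: 21 6-fluoro-2,4-bis(methoxymethoxy)-3-(3-methylbut-2-enyl)benzoyl chloride
Conditions: 1-chloro-N,N,2-trimethylprop-1-en-1-amine (1.2 equiv), CH2Cl2, 0 °C → rt; used at once as a solution
Reagents that add atoms: 1-chloro-N,N,2-trimethylprop-1-en-1-amine, CC(C)=C(Cl)N(C)C
Why: The α-chloroenamine converts the acid to its chloride under neutral conditions (the proton ends on the amide by-product), so no HCl is formed that could cleave the acetals or add to the prenyl group.

Step 12
Reactants: 13 2-[(3R)-3,5-bis(methoxymethoxy)-2,2-dimethylchroman-6-yl]acetaldehyde; 21 6-fluoro-2,4-bis(methoxymethoxy)-3-(3-methylbut-2-enyl)benzoyl chloride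
Product: 23 2-[(3R)-3,5-bis(methoxymethoxy)-2,2-dimethylchroman-6-yl]-1-[6-fluoro-2,4-bis(methoxymethoxy)-3-(3-methylbut-2-enyl)phenyl]-3-(morpholin-4-yl)prop-2-en-1-one, via enamine 22 (not isolated)
Conditions: morpholine (1.0 equiv), 4 Å molecular sieves, toluene, rt; filter, concentrate; 21, Et3N, toluene, 0 °C → rt
Reagents that add atoms: morpholine, C1COCCN1
Why: Condensation gives the conjugated (E)-enamine 22, which is C-acylated at its aryl-bearing carbon by the aroyl chloride (Stork enamine acylation), Et3N taking up HCl to leave the push–pull enaminone.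

Step 13
Reactants: 23 2-[(3R)-3,5-bis(methoxymethoxy)-2,2-dimethylchroman-6-yl]-1-[6-fluoro-2,4-bis(methoxymethoxy)-3-(3-methylbut-2-enyl)phenyl]-3-(morpholin-4-yl)prop-2-en-1-one
Product: 25 3-[(3R)-3,5-bis(methoxymethoxy)-2,2-dimethylchroman-6-yl]-5,7-bis(methoxymethoxy)-6-(3-methylbut-2-enyl)-4H-chromen-4-one, via enol 24 (not isolated)
Conditions: AcOH–H2O–THF, rt; then K2CO3, DMF, 80 °C
Reagents that add atoms: water, O
Why: Mild acid hydrolyses the vinylogous amide to the hydroxymethylene ketone 24, whose enolate oxygen then displaces the fluoride ortho to the aryl ketone by intramolecular nucleophilic aromatic substitution (addition–elimination, closing ring C), the two acetal oxygens being meta to the reacting carbon and therefore not deactivating it.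

Step 14
Reactants: 25 3-[(3R)-3,5-bis(methoxymethoxy)-2,2-dimethylchroman-6-yl]-5,7-bis(methoxymethoxy)-6-(3-methylbut-2-enyl)-4H-chromen-4-one
Product: 26 3-[(3R)-3,5-dihydroxy-2,2-dimethylchroman-6-yl]-5,7-dihydroxy-6-(3-methylbut-2-enyl)-4H-chromen-4-one (CNP0194496.1)
Conditions: 3 M aq. HCl–MeOH, 50 °C
Reagents that add atoms: none
Why: Acid-catalysed methanolysis of the four methoxymethyl acetals (transacetalisation to dimethoxymethane); the C3'' carbinol, the tertiary aryl ether of ring D and the prenyl group are expected to survive if the reaction is stopped at completion.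

**Compound list**

1 | 2,6-dihydroxybenzaldehyde | O=Cc1c(O)cccc1O | starting material
2 | allyl bromide (3-bromoprop-1-ene) | C=CCBr | starting material
3 | 2-(allyloxy)-6-hydroxybenzaldehyde | O=Cc1c(O)cccc1OCC=C | intermediate
4 | 3-(allyloxy)-2-(hydroxymethyl)phenol | OCc1c(O)cccc1OCC=C | intermediate
5 | 2-methylprop-1-enylboronic acid pinacol ester | CC(C)=CB1OC(C)(C)C(C)(C)O1 | starting material
6 | 5-(allyloxy)-6-methylidenecyclohexa-2,4-dien-1-one (ortho-quinone methide) | C=CCOC1=CC=CC(=O)C1=C | intermediate
7 | (3R)-5-(allyloxy)-2,2-dimethyl-3-(4,4,5,5-tetramethyl-1,3,2-dioxaborolan-2-yl)chroman | C=CCOc1cccc2c1C[C@@H](B1OC(C)(C)C(C)(C)O1)C(C)(C)O2 | intermediate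
8 | (3R)-5-(allyloxy)-2,2-dimethylchroman-3-ol | C=CCOc1cccc2c1C[C@@H](O)C(C)(C)O2 | intermediate
9 | (3R)-6-allyl-3-hydroxy-2,2-dimethyl-4,6-dihydro-3H-chromen-5-one (Claisen dienone, C6 epimers) | C=CCC1C=CC2=C(C[C@@H](O)C(C)(C)O2)C1=O | intermediate
10 | (3R)-6-allyl-2,2-dimethylchroman-3,5-diol | C=CCc1ccc2c(c1O)C[C@@H](O)C(C)(C)O2 | intermediate
11 | (3R)-6-allyl-3,5-bis(methoxymethoxy)-2,2-dimethylchroman | C=CCc1ccc2c(c1OCOC)C[C@@H](OCOC)C(C)(C)O2 | intermediate
12 | 3-[(3R)-3,5-bis(methoxymethoxy)-2,2-dimethylchroman-6-yl]propane-1,2-diol (side-chain epimers) | OCC(O)Cc1ccc2c(c1OCOC)C[C@@H](OCOC)C(C)(C)O2 | intermediate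
13 | 2-[(3R)-3,5-bis(methoxymethoxy)-2,2-dimethylchroman-6-yl]acetaldehyde | O=CCc1ccc2c(c1OCOC)C[C@@H](OCOC)C(C)(C)O2 | intermediate
14 | 5-fluororesorcinol | Oc1cc(O)cc(F)c1 | starting material
15 | 1-fluoro-3,5-bis(methoxymethoxy)benzene | COCOc1cc(F)cc(OCOC)c1 | intermediate
16 | 1-bromo-3-methylbut-2-ene | CC(C)=CCBr | starting material
17 | [4-fluoro-2,6-bis(methoxymethoxy)phenyl]lithium | [Li]c1c(OCOC)cc(F)cc1OCOC | intermediate
18 | 5-fluoro-1,3-bis(methoxymethoxy)-2-(3-methylbut-2-enyl)benzene | CC(C)=CCc1c(OCOC)cc(F)cc1OCOC | intermediate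
19 | [6-fluoro-2,4-bis(methoxymethoxy)-3-(3-methylbut-2-enyl)phenyl]lithium | [Li]c1c(F)cc(OCOC)c(CC=C(C)C)c1OCOC | intermediate
20 | 6-fluoro-2,4-bis(methoxymethoxy)-3-(3-methylbut-2-enyl)benzoic acid | OC(=O)c1c(F)cc(OCOC)c(CC=C(C)C)c1OCOC | intermediate
21 | 6-fluoro-2,4-bis(methoxymethoxy)-3-(3-methylbut-2-enyl)benzoyl chloride | O=C(Cl)c1c(F)cc(OCOC)c(CC=C(C)C)c1OCOC | intermediate
22 | 4-[(E)-2-[(3R)-3,5-bis(methoxymethoxy)-2,2-dimethylchroman-6-yl]ethenyl]morpholine | O1CCN(CC1)/C=C/c1ccc2c(c1OCOC)C[C@@H](OCOC)C(C)(C)O2 | intermediate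
23 | 2-[(3R)-3,5-bis(methoxymethoxy)-2,2-dimethylchroman-6-yl]-1-[6-fluoro-2,4-bis(methoxymethoxy)-3-(3-methylbut-2-enyl)phenyl]-3-(morpholin-4-yl)prop-2-en-1-one (alkene geometry not specified) | O=C(C(=CN1CCOCC1)c1ccc2c(c1OCOC)C[C@@H](OCOC)C(C)(C)O2)c1c(F)cc(OCOC)c(CC=C(C)C)c1OCOC | intermediate
24 | 2-[(3R)-3,5-bis(methoxymethoxy)-2,2-dimethylchroman-6-yl]-1-[6-fluoro-2,4-bis(methoxymethoxy)-3-(3-methylbut-2-enyl)phenyl]-3-hydroxyprop-2-en-1-one (enol form) | O=C(C(=CO)c1ccc2c(c1OCOC)C[C@@H](OCOC)C(C)(C)O2)c1c(F)cc(OCOC)c(CC=C(C)C)c1OCOC | intermediate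
25 | 3-[(3R)-3,5-bis(methoxymethoxy)-2,2-dimethylchroman-6-yl]-5,7-bis(methoxymethoxy)-6-(3-methylbut-2-enyl)-4H-chromen-4-one | CC(C)=CCc1c(OCOC)cc2occ(-c3ccc4c(c3OCOC)C[C@@H](OCOC)C(C)(C)O4)c(=O)c2c1OCOC | intermediate
26 | 3-[(3R)-3,5-dihydroxy-2,2-dimethylchroman-6-yl]-5,7-dihydroxy-6-(3-methylbut-2-enyl)-4H-chromen-4-one | CC(C)=CCc1c(O)cc2occ(-c3ccc4c(c3O)C[C@@H](O)C(C)(C)O4)c(=O)c2c1O | target

**Step count and risks**

Total steps: 14. Longest linear sequence: 10 steps (steps 1–7, then 12–14); the ring A branch (steps 8–11) joins at step 12.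

Step 3 (Proposed new method). The electron-rich precursor may alkylate itself faster than the weakly nucleophilic alkenylboronate captures the quinone methide, the alkenyl group may be transferred with loss of boron, or facial discrimination may be weak. The fallback uses known chemistry, sets out from 3 and returns at 8, bypassing steps 2–4. 2-Methylprop-1-enylmagnesium bromide (3 equiv, THF, 0 °C) adds to the aldehyde of 3 to give 3-(allyloxy)-2-(1-hydroxy-3-methylbut-2-enyl)phenol F1. Warming in toluene at 80 °C dehydrates it to the alkenyl quinone methide 5-(allyloxy)-6-(3-methylbut-2-enylidene)cyclohexa-2,4-dien-1-one F2, which closes by oxa-6π electrocyclisation to 5-(allyloxy)-2,2-dimethyl-2H-chromene F3. Jacobsen–Katsuki epoxidation with (R,R)-N,N'-bis(3,5-di-tert-butylsalicylidene)-1,2-cyclohexanediaminomanganese chloride, NaOCl and 4-phenylpyridine N-oxide in CH2Cl2 at 0 °C should give (3R,4R)-5-(allyloxy)-3,4-epoxy-2,2-dimethylchroman F4; the conjugated cis-alkene is expected to react and the allyl ether not. LiAlH4 in THF should open the epoxide by hydride attack at the benzylic C4, leaving the C3 oxygen in place and giving 8.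

Step 12. C-acylation of the hindered, conjugated enamine may be outpaced by N-acylation or by hydrolysis of the acid chloride, so that the C3–C4 bond does not form. The fallback sets out from 13 and from aryllithium 19 (made from 18 as in step 10) and returns at 24. Addition of 19 to aldehyde 13 in THF at −78 °C should give 1-[6-fluoro-2,4-bis(methoxymethoxy)-3-(3-methylbut-2-enyl)phenyl]-2-[(3R)-3,5-bis(methoxymethoxy)-2,2-dimethylchroman-6-yl]ethanol F5 as a mixture of carbinol epimers. Dess–Martin oxidation should give the deoxybenzoin 1-[6-fluoro-2,4-bis(methoxymethoxy)-3-(3-methylbut-2-enyl)phenyl]-2-[(3R)-3,5-bis(methoxymethoxy)-2,2-dimethylchroman-6-yl]ethanone F6. Claisen formylation with ethyl formate and NaH in THF then gives 24 as its sodium enolate, which enters the second stage of step 13.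

Step 9. Deprotonation may leak to the position next to fluorine instead of the one between the two acetal oxygens, giving the wrong prenyl isomer or, on warming, loss of LiF. The fallback sets out from 14 and returns at 17, placing the metal by halogen–metal exchange. Iodination of 14 between the hydroxyls (I2, NaHCO3, H2O, 0 °C) should give 5-fluoro-2-iodobenzene-1,3-diol F7. MOMCl and iPr2NEt in CH2Cl2 give 5-fluoro-2-iodo-1,3-bis(methoxymethoxy)benzene F8. n-BuLi in THF at −78 °C exchanges iodine for lithium to give 17 at a defined position, which is prenylated to 18 as in step 9.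

**Further compounds**

F1 | step 3 | 3-(allyloxy)-2-(1-hydroxy-3-methylbut-2-enyl)phenol | CC(C)=CC(O)c1c(O)cccc1OCC=C
F2 | step 3 | 5-(allyloxy)-6-(3-methylbut-2-enylidene)cyclohexa-2,4-dien-1-one | CC(C)=CC=C1C(=O)C=CC=C1OCC=C
F3 | step 3 | 5-(allyloxy)-2,2-dimethyl-2H-chromene | C=CCOc1cccc2c1C=CC(C)(C)O2
F4 | step 3 | (3R,4R)-5-(allyloxy)-3,4-epoxy-2,2-dimethylchroman | C=CCOc1cccc2c1[C@H]3O[C@H]3C(C)(C)O2
F5 | step 12 | 1-[6-fluoro-2,4-bis(methoxymethoxy)-3-(3-methylbut-2-enyl)phenyl]-2-[(3R)-3,5-bis(methoxymethoxy)-2,2-dimethylchroman-6-yl]ethanol | OC(Cc1ccc2c(c1OCOC)C[C@@H](OCOC)C(C)(C)O2)c1c(F)cc(OCOC)c(CC=C(C)C)c1OCOC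
F6 | step 12 | 1-[6-fluoro-2,4-bis(methoxymethoxy)-3-(3-methylbut-2-enyl)phenyl]-2-[(3R)-3,5-bis(methoxymethoxy)-2,2-dimethylchroman-6-yl]ethanone | O=C(Cc1ccc2c(c1OCOC)C[C@@H](OCOC)C(C)(C)O2)c1c(F)cc(OCOC)c(CC=C(C)C)c1OCOC
F7 | step 9 | 5-fluoro-2-iodobenzene-1,3-diol | Oc1cc(F)cc(O)c1I
F8 | step 9 | 5-fluoro-2-iodo-1,3-bis(methoxymethoxy)benzene | COCOc1cc(F)cc(OCOC)c1I
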